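The target, the (Z)-sinapyl half ester of (R)-3-hydroxy-3-methylglutaric acid, is unmasked last by removing two silyl ethers (phenol O and tertiary O).
Key disconnection: the bond from aromatic C-1 to the vinylic CH. It is made by a Zweifel olefination between 4-silyloxy-3,5-dimethoxyphenyllithium and the (E)-alkenyl pinacol boronate of the complete glutarate half ester. The same operation inverts E to Z, so the bond and the cis geometry arrive together and without palladium.
Enabling feature: the vinylic carbon on aromatic C-1 bears only H and belongs to an unbranched Ar–CH=CH–CH2–O unit, so it can first carry boron in the easily available E form. The ring (H at C-2/C-6, O-donors at C-3, C-4, C-5) is the only carbon ligand on boron that can migrate.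
Boronate half: (R)-mevalonolactone supplies the carbinol centre. Saponification, O-alkylation of the C-1 carboxylate with (E)-ClCH2CH=CH–Bpin and oxidation of C-5 to the acid tell the two arms apart.
No ring of the target is built: the benzene ring is bought as 4-bromo-2,6-dimethoxyphenol, the lactone ring is opened in step 2, and the dioxaborolane, the only temporary ring, leaves in step 5.

Key step: step 5

Assumption: the carbinol centre of the target is read as (3R), because CH2CO2-allyl ranks above CH2CO2H. With the esterified arm coming from C-1 and the free acid from C-5, this is the spatial arrangement of natural (R)-mevalonolactone.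

Step 1
Reactants: 1 4-bromo-2,6-dimethoxyphenol
Product: 2 (4-bromo-2,6-dimethoxyphenoxy)(tert-butyl)dimethylsilane
Conditions: TBSCl, imidazole, DMF, rt
Reagents that add atoms: tert-butyldimethylsilyl chloride, CC(C)(C)[Si](C)(C)Cl
Why: Imidazole-promoted silyl ether formation caps the phenol, which would otherwise quench the aryllithium and be iodinated or oxidised by iodine, and a silyl ether flanked by two methoxy groups should survive n-BuLi and cold methoxide.

Step 2
Reactants: 3 (R)-mevalonolactone; 4 (E)-2-(3-chloroprop-1-enyl)-4,4,5,5-tetramethyl-1,3,2-dioxaborolane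
Product: 6 (E)-3-(pinacolboryl)allyl (3R)-3,5-dihydroxy-3-methylpentanoate, via potassium mevalonate 5 (not isolated)
Conditions: KOH (1.0 equiv), MeOH–H2O, rt, evaporate and dry (toluene azeotrope); then 4, NaI (10 mol %), DMF, rt
Reagents that add atoms: potassium hydroxide, [K+].[OH-]
Why: Lactone saponification followed by SN2 O-alkylation of the carboxylate with the allylic chloride avoids the unfavourable alcoholysis equilibrium of the lactone, touches no bond at C-3 so the purchased (R) centre is carried over unchanged, and brings in the E-alkenylboronate ready-made.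

Step 3
Reactants: 6 (E)-3-(pinacolboryl)allyl (3R)-3,5-dihydroxy-3-methylpentanoate
Product: 8 (3R)-3-hydroxy-3-methyl-5-oxo-5-[(E)-3-(pinacolboryl)allyloxy]pentanoic acid, via aldehyde 7 (not isolated)
Conditions: TEMPO (20 mol %), PhI(OAc)2 (2.2 equiv), MeCN–H2O, 0 °C to rt
Reagents that add atoms: water, O
Why: Nitroxyl-catalysed oxidation (TEMPO/PhI(OAc)2) takes only the primary alcohol through aldehyde 7 and its hydrate to the acid, and the mildly acidic, peroxide-free medium should leave the tertiary alcohol, the ester and the pinacol alkenylboronate alone, so the two arms at C-3 now differ as ester and acid in the required sense.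

Step 4
Reactants: 8 (3R)-3-hydroxy-3-methyl-5-oxo-5-[(E)-3-(pinacolboryl)allyloxy]pentanoic acid
Product: 10 (3R)-3-methyl-5-oxo-5-[(E)-3-(pinacolboryl)allyloxy]-3-(triethylsilyloxy)pentanoic acid, via bis-silyl derivative 9 (not isolated)
Conditions: TESOTf (2.5 equiv), 2,6-lutidine, CH2Cl2, −78 to 0 °C; then THF–H2O (pH 7 buffer), rt
Reagents that add atoms: triethylsilyl triflate, CC[Si](CC)(CC)OS(=O)(=O)C(F)(F)F
Why: Silyl triflate silylation is strong enough for the hindered tertiary alcohol and also silylates the acid, and the far more labile silyl ester of 9 is hydrolysed selectively by water, so only the β-hydroxy group stays masked (no retro-aldol cleavage and no quench of the aryllithium in step 5).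

Step 5
Reactants: 10 (3R)-3-methyl-5-oxo-5-[(E)-3-(pinacolboryl)allyloxy]-3-(triethylsilyloxy)pentanoic acid; 2 (4-bromo-2,6-dimethoxyphenoxy)(tert-butyl)dimethylsilane
Product: 16 (3R)-5-[(Z)-3-(4-tert-butyldimethylsilyloxy-3,5-dimethoxyphenyl)allyloxy]-3-methyl-5-oxo-3-(triethylsilyloxy)pentanoic acid, via sodium carboxylate 11 (not isolated), via aryllithium 12 (not isolated), via boronate complex 13 (not isolated), via iodo boronic ester 14 (not isolated), via sodium salt 15 (not isolated)
Conditions: 10, NaH (1.0 equiv), THF, 0 °C; 2, n-BuLi (1.0 equiv), THF, −78 °C, then by cannula into the carboxylate at −78 °C; I2 (1.0 equiv), THF, −78 °C, dark; NaOMe (2 equiv), MeOH, −78 to −20 °C; aq Na2S2O3 wash, dilute HCl to pH 4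
Reagents that add atoms: none
Why: Zweifel olefination: aryllithium 12 fills the empty p orbital on boron of 11 to give the tetracoordinate boronate 13, iodine attacks its electron-rich C=C to form an iodonium ion, and the aryl ring migrates from boron to the adjacent carbon anti to the breaking C–I bond (1,2-metallate shift), which makes the aromatic C-1–CH bond and gives 14. Methoxide then binds to boron and B and I leave antiperiplanar, so anti addition followed by anti elimination converts the E-alkenylboronate stereospecifically into the Z-alkene; the closest known reaction type is the iodine/methoxide coupling of (E)-alkenyl pinacol boronates with aryllithium reagents. No ring is closed and no lasting stereocentre is made: the two transient centres of 14 (fixed relative configuration, both alkene faces attacked) are destroyed again, and the remote silylated C-3 centre has no acidic or ionisable bond that these reagents touch. Boron must win over carbonyl: one carboxyl group is shut down as its sodium salt, the allylic ester carbonyl is neopentyl-type (CH2 next to the fully substituted C-3 with its OSiEt3 group), complexation at boron at −78 °C is much faster, and adding iodine immediately forestalls a slow allylic displacement of the carboxylate from 13. Iodine must attack the alkenyl and not the aryl ligand: the alkenyl π bond of 13 is the most nucleophilic site, iodine is too weak an electrophile for the silyl-capped ring at −78 °C, and of the four ligands on boron only the aryl carbon can migrate to the iodonium carbon. Because no palladium(0) is present the allylic ester cannot ionise, and working in the dark with one equivalent of iodine and a cold reductive wash guards the Z-alkene against iodine-catalysed isomerisation.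

Step 6
Reactants: 16 (3R)-5-[(Z)-3-(4-tert-butyldimethylsilyloxy-3,5-dimethoxyphenyl)allyloxy]-3-methyl-5-oxo-3-(triethylsilyloxy)pentanoic acid
Product: 17 (3R)-3-hydroxy-5-[(2Z)-3-(4-hydroxy-3,5-dimethoxyphenyl)prop-2-enyloxy]-3-methyl-5-oxopentanoic acid (target)
Conditions: HF·pyridine, pyridine, THF, 0 °C to rt, dark, plastic vessel; pH 4 buffer work-up
Reagents that add atoms: none
Why: Fluoride-mediated desilylation with buffered HF·pyridine cleaves the phenolic and the tertiary silyl ether through Si–F bond formation at mildly acidic pH, where ester hydrolysis, phenoxide-driven loss of the allylic carboxylate and any change at C-3 (no acidic hydrogen) should not occur, and exclusion of light protects the Z-alkene.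

Compound list
1 | 4-bromo-2,6-dimethoxyphenol | COc1cc(Br)cc(OC)c1O | starting material
2 | (4-bromo-2,6-dimethoxyphenoxy)(tert-butyl)dimethylsilane | COc1cc(Br)cc(OC)c1O[Si](C)(C)C(C)(C)C | intermediate
3 | (R)-mevalonolactone, (4R)-4-hydroxy-4-methyloxan-2-one | O=C1C[C@](C)(O)CCO1 | starting material
4 | (E)-2-(3-chloroprop-1-enyl)-4,4,5,5-tetramethyl-1,3,2-dioxaborolane | ClC/C=C/B1OC(C)(C)C(C)(C)O1 | starting material
5 | potassium (3R)-3,5-dihydroxy-3-methylpentanoate (potassium mevalonate) | [K+].[O-]C(=O)C[C@](C)(O)CCO | intermediate
6 | (E)-3-(pinacolboryl)allyl (3R)-3,5-dihydroxy-3-methylpentanoate | CC1(C)OB(/C=C/COC(=O)C[C@](C)(O)CCO)OC1(C)C | intermediate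
7 | (E)-3-(pinacolboryl)allyl (3R)-3-hydroxy-3-methyl-5-oxopentanoate (aldehyde) | CC1(C)OB(/C=C/COC(=O)C[C@](C)(O)CC=O)OC1(C)C | intermediate
8 | (3R)-3-hydroxy-3-methyl-5-oxo-5-[(E)-3-(pinacolboryl)allyloxy]pentanoic acid | CC1(C)OB(/C=C/COC(=O)C[C@](C)(O)CC(=O)O)OC1(C)C | intermediate
9 | triethylsilyl ester and triethylsilyl ether of 8 (spatial arrangement at C-3 unchanged) | CC1(C)OB(/C=C/COC(=O)C[C@](C)(O[Si](CC)(CC)CC)CC(=O)O[Si](CC)(CC)CC)OC1(C)C | intermediate
10 | (3R)-3-methyl-5-oxo-5-[(E)-3-(pinacolboryl)allyloxy]-3-(triethylsilyloxy)pentanoic acid | CC1(C)OB(/C=C/COC(=O)C[C@](C)(O[Si](CC)(CC)CC)CC(=O)O)OC1(C)C | intermediate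
11 | sodium salt of 10 | [Na+].CC1(C)OB(/C=C/COC(=O)C[C@](C)(O[Si](CC)(CC)CC)CC(=O)[O-])OC1(C)C | intermediate
12 | 4-(tert-butyldimethylsilyloxy)-3,5-dimethoxyphenyllithium | [Li]c1cc(OC)c(O[Si](C)(C)C(C)(C)C)c(OC)c1 | intermediate
13 | lithium sodium salt of the aryl(E-alkenyl)pinacolatoborate carboxylate | [Li+].[Na+].COc1cc(cc(OC)c1O[Si](C)(C)C(C)(C)C)[B-]1(/C=C/COC(=O)C[C@](C)(O[Si](CC)(CC)CC)CC(=O)[O-])OC(C)(C)C(C)(C)O1 | intermediate
14 | sodium salt of the 1-aryl-1-(pinacolboryl)-2-iodopropyl ester from anti addition (one of the two facial isomers drawn; the other has both new centres inverted) | [Na+].COc1cc(cc(OC)c1O[Si](C)(C)C(C)(C)C)[C@H](B1OC(C)(C)C(C)(C)O1)[C@@H](I)COC(=O)C[C@](C)(O[Si](CC)(CC)CC)CC(=O)[O-] | intermediate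
15 | sodium salt of 16 | [Na+].COc1cc(/C=C\COC(=O)C[C@](C)(O[Si](CC)(CC)CC)CC(=O)[O-])cc(OC)c1O[Si](C)(C)C(C)(C)C | intermediate
16 | (3R)-5-[(Z)-3-(4-tert-butyldimethylsilyloxy-3,5-dimethoxyphenyl)allyloxy]-3-methyl-5-oxo-3-(triethylsilyloxy)pentanoic acid | COc1cc(/C=C\COC(=O)C[C@](C)(O[Si](CC)(CC)CC)CC(=O)O)cc(OC)c1O[Si](C)(C)C(C)(C)C | intermediate
17 | (3R)-3-hydroxy-5-[(2Z)-3-(4-hydroxy-3,5-dimethoxyphenyl)prop-2-enyloxy]-3-methyl-5-oxopentanoic acid | COc1cc(/C=C\COC(=O)C[C@](C)(O)CC(=O)O)cc(OC)c1O | target

Total step count: 6. Longest linear sequence: 5 steps (steps 2 to 6, from 3).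

Steps most likely to fail

Step 5. The aryllithium or the methoxide may attack the allylic ester. Iodine may attack the electron-rich aryl ligand instead of the alkenyl ligand, which would transfer the alkenyl group with retention and erode the Z geometry. Traces of iodine may also isomerise the Z-alkene. The fallback sets out from 10 and 2 and separates bond formation from geometry. Suzuki–Miyaura coupling (SPhos–palladium precatalyst, K3PO4, THF–H2O, 40 °C) joins the same two carbons with retention and gives the (E)-configured bis-silyl ether acid F1. Visible-light triplet sensitisation (fac-Ir(ppy)3, blue LED, MeCN, rt) is a contra-thermodynamic E-to-Z isomerisation of styrenes that mirrors the likely photochemical origin of cis-sinapyl esters, and it should enrich the Z-isomer. The Z-isomer is separated from remaining F1 on silver nitrate-impregnated silica and comes back to the route at 16.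

Step 6. Once the para-phenol is free, the allylic C–O bond may ionise under the acidic fluoride conditions. The alkene may isomerise, and the hindered tertiary silyl ether may be cleaved too slowly for both to be avoided. The fallback sets out from 16 and unmasks in two orthogonal stages with the phenol last. AcOH–THF–H2O at rt removes only the triethylsilyl ether while the phenol is still capped and gives the phenol-silylated hydroxy acid F2. KHF2 in MeOH at rt, which is selective for phenolic silyl ethers and nearly neutral, then releases the phenol and comes back at 17.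

Step 3. The alkenyl C–B bond may be oxidised or hydrolysed in the aqueous oxidising medium. The δ-hydroxy ester may also relactonise, with loss of the allylic alcohol, before it is oxidised. The fallback sets out from 5 and brings in boron only after the oxidation. Alkylation with allyl bromide (DMF, rt) gives allyl (R)-mevalonate F3. The same nitroxyl oxidation, run at once, gives by way of the aldehyde F4 the allyl half ester F5. Cross-metathesis of F5 with vinylboronic acid pinacol ester (second-generation Hoveyda–Grubbs catalyst, CH2Cl2, 40 °C) tolerates the free acid and alcohol, should favour the E-alkenylboronate, and comes back at 8.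

Further compounds
F1 | step 5 | (3R)-5-[(E)-3-(4-tert-butyldimethylsilyloxy-3,5-dimethoxyphenyl)allyloxy]-3-methyl-5-oxo-3-(triethylsilyloxy)pentanoic acid | COc1cc(/C=C/COC(=O)C[C@](C)(O[Si](CC)(CC)CC)CC(=O)O)cc(OC)c1O[Si](C)(C)C(C)(C)C
F2 | step 6 | (3R)-5-[(Z)-3-(4-tert-butyldimethylsilyloxy-3,5-dimethoxyphenyl)allyloxy]-3-hydroxy-3-methyl-5-oxopentanoic acid | COc1cc(/C=C\COC(=O)C[C@](C)(O)CC(=O)O)cc(OC)c1O[Si](C)(C)C(C)(C)C
F3 | step 3 | allyl (3R)-3,5-dihydroxy-3-methylpentanoate | C=CCOC(=O)C[C@](C)(O)CCO
F4 | step 3 | allyl (3R)-3-hydroxy-3-methyl-5-oxopentanoate | C=CCOC(=O)C[C@](C)(O)CC=O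
F5 | step 3 | (3R)-5-(allyloxy)-3-hydroxy-3-methyl-5-oxopentanoic acid | C=CCOC(=O)C[C@](C)(O)CC(=O)O
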